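## Structural features

The target 23 is a monocyclic dibromo sesquiterpenoid, numbered here as a farnesane: ring A is a cyclohexane (C6–C11) carrying an exocyclic methylene at C7 (C7=C15), a gem-dimethyl group at C11, bromine at C8 and at C10, and at C6 a two-carbon tether (C5–C4) that ends in the tertiary allylic carbinol C3 with its vinyl group C1=C2. The four stereocentres are 3S, 6S, 8R and 10R; the three ring centres stand 1,3 to one another (C6 and C8 across the sp2 carbon C7, C6 and C10 across the quaternary C11, C8 and C10 across C9), with the C8 bromide cis to the C6 chain and the C10 bromide trans to both. The C8 bromide is secondary and allylic, so ionisation or SN2′ exchange would turn it into the conjugated primary bromide (C7=C8, bromine on C15) and base would eliminate it; it has to be made late and under kinetic control. The C10 bromide is secondary and neopentylic, so substitution there is slow and cationic conditions invite methyl migration from C11. The tertiary allylic alcohol is acid-labile and, when free, a nucleophile toward any cation generated at C7. The real difficulty therefore lies in the two C–Br stereocentres on either side of C9 and in the C3 centre, which is insulated from the ring by two methylene groups and cannot be set by relay, not in the carbon skeleton. The key step exploits the fact that the unit C8(Br)–C7(=C15) of ring A is the allylic-transposition product of an allylsilane Me3Si–C15–C7=C8, whose endocyclic C7=C8 bond is a metathesis retron.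

## Logic of the disconnections

23 ⇒ 22. The O–H bond at C3 is exchanged for O–SiEt3. A free C3 hydroxyl could capture the cation formed at C7 in the preceding bromination (closing a six-membered ether) and would interfere with the enolate, organocerium and phosphonium steps further back. The skeleton is not simplified, but the group becomes a spectator that lasts from step 7 to step 12. The demand is an unmasking reagent that is neither basic nor a source of nucleophilic halide, because 22 and 23 carry the kinetic allylic bromide.

22 ⇒ 21. The C8–Br bond is cut and the alkene is moved back from C7=C15 to C7=C8, with silicon placed on C15. The position of silicon then dictates where bromine enters, so the contra-thermodynamic secondary bromide is reached without allylic C–H bromination. The most fragile function and one stereocentre disappear. The forward step must deliver bromine to C8 on the face of the C6 chain, in a medium free of acid and bromide ion.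

21 ⇒ 20. The C7=C8 double bond of ring A is cut and each end is capped with a methylene group. It is the one ring bond whose formation needs no polar activation next to the C10 bromide, and both termini are plain alkenes. The ring is removed: 20 is an acyclic triene whose stereocentres C6 and C10 flank C11. The catalyst must start at the C8 vinyl group and close onto the 1,1-disubstituted C7 alkene while ignoring C1=C2.

20 ⇒ 19. The C10–Br bond is exchanged for a C10–O bond of opposite configuration. A C10 carbinol can be made by reagent-controlled carbonyl allylation, and its oxygen can serve as a lactone oxygen further back. The demand is an SN2 displacement with inversion at a neopentylic secondary carbon in the presence of an allylsilane. The C6 descriptor changes from S in 19 to R in 20 only because bromine raises the rank of the C11 branch; the geometry is unchanged.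

19 ⇒ 16 + 17. Both bonds from C7 to its one-carbon substituents are cut (C7–C15 and the C7=CH2 bond whose methylene is later lost in the ring closure). C7 becomes a lactone carbonyl and the C10 oxygen the ring oxygen. Two equivalents of 17 build the 2-(silylmethyl)allyl unit, and the same operation frees the C10 hydroxyl. The demand is double addition to a hindered carbonyl without enolisation at C6, then loss of only one silyl group.

16 ⇒ 7 + 14. The C5–C6 bond is cut. C6 is α to the lactone carbonyl, so the bond forms by enolate alkylation. The cut separates the remote C3 centre (in 14) from the ring stereocentres (in 7), makes the route convergent, and lets the five-membered ring of 7 control C6. The demand is alkylation of a hindered enolate by a hindered primary iodide, anti to the C10 substituent.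

7 ⇒ 3 + 4. The C9–C10 bond is cut and the lactone C–O bond is traced back to the ester. Allyl addition to the C10 aldehyde sets the carbinol and brings in C8–C9 with the terminal alkene needed for ring closure. A halolactonisation followed by vinyl coupling was weighed for the same centre and set aside: enantiocontrol in halocyclisation of a monosubstituted alkene on a quaternary carbon is less secure, and an alkyl iodide with a β-acyloxy group tends to fragment under coupling conditions. The allylation also saves one step. The demand is high enantioselectivity with an α-quaternary aldehyde and no attack on the ester.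

3 ⇒ 1. The C10=O bond is traced to the C=C bond of 1, whose terminal CH2 is discarded. 1 already holds C6, C7, C10, C11 and both methyls. The only demand is a reductive work-up that stops at the aldehyde.

14 ⇒ 13. The O–Si bond at C3 is cut. The carbinol must be masked before the enolate step. The demand is silylation of a tertiary alcohol without touching the primary iodide.

13 ⇒ 12. The C5–I bond is exchanged for C5–OH. The demand is selectivity for the primary over the tertiary allylic hydroxyl.

12 ⇒ 10. The C1=C2 π bond is traced to a C1–Se bond. The vinyl group is latent in a selenide that survives hydride reduction. The demand is oxidation at selenium only and a clean syn-elimination to the terminal alkene.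

10 ⇒ 9. C5 is returned to the carboxylic acid oxidation level. No selectivity issue arises.

9 ⇒ 8. The C1–Se bond is cut and the alkyl–oxygen bond of the lactone restored. The two two-carbon arms of the carbinol are distinguishable only while the lactone is closed. The O-alkyl arm must become the vinyl group and the acyl arm C4–C5: the vinyl-bearing arm outranks the other in 23 while the order is reversed in 8, so the R centre of 8 becomes 3S. The demand is clean SN2 attack at the O-alkyl carbon, not at the carbonyl.

## Other disconnections considered

Alternative 1: Bromo-Prins carbocyclisation. The cuts are C8–C9 and C10–Br. The α-methylene aldehyde A1 (C6 already set, vinyl on C11, ester as the future C3 terminus) would be treated with TiBr4 at low temperature. The Lewis acid activates C8, the vinyl carbon C9 attacks it, and bromide quenches the C10 cation to give the bromohydrin A2.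
- In its favour: the ring and the neopentylic C10–Br bond arise together from a cation–bromide pair, so no substitution at a neopentylic carbinol is needed. On this point it is better than the chosen plan, whose step 10 must force an SN2 at C10. A chair-like transition state with the C6 arm equatorial could relay C6 to C8 and C10, and the ring is reached in fewer steps.
- Against it: the C10 cation is secondary and next to the quaternary C11, so methyl migration and proton loss compete with bromide capture. A monosubstituted vinyl group is a weak π-nucleophile for a conjugated aldehyde. C8 arrives as a carbinol and must be exchanged for bromide with inversion at an allylic position, where SN2′ leakage to the primary bromide threatens. The C3 centre would have to be built late from the ester terminus by addition to a methyl ketone with no control element.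
- Comparison: the two plans are equal in needing one invertive C–O to C–Br exchange (C8 there, C10 here). Alternative 1 is shorter to ring A, but weaker on the C8 bromide (set directly by SE2′ in the chosen plan) and much weaker on C3 (imported from 8 in the chosen plan).

Alternative 2: Reductive enyne cyclisation. The cut is C6–C7. The 1,7-enyne A3 (terminal alkyne C15≡C7, E-alkene C5=C6, anti silyloxy groups at C8 and C10, C3 in place) would be treated with Pd2(dba)3, acetic acid and triethylsilane. The hydride acetate of divalent palladium formed from zerovalent palladium adds to the alkyne, the C7 vinylpalladium inserts C6=C5 in a 6-exo sense, and the silane reduces the C5–Pd bond to give A4.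
- In its favour: the exocyclic methylene is created in the ring-forming step, and that step also creates the C6 stereocentre. On this count it is better than the chosen key step, which creates none. The C8 and C10 oxygen stereocentres are reachable by dependable carbonyl-addition chemistry, and C3 is carried from the chiral pool as in the chosen plan (equal).
- Against it: the insertion must engage a 1,2-disubstituted alkene whose carbon C6 is bonded to the quaternary C11. Facial selectivity at C6 rests on a chair-like transition state with only the C10 silyloxy group nearby. The C1=C2 vinyl group and the product methylene are also substrates for palladium hydride. After cyclisation two carbinols must be exchanged for bromide with inversion, one neopentylic on a ring and one allylic.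
- Comparison: the hardest operation of the chosen plan would be required twice, and the precursor A3 is longer to assemble than 20. The chosen plan makes the allylic bromide without any carbinol at C8.

Alternative 3: Michael–Claisen [3+3] annulation. The cuts are C6–C11 and C9–C10. The enone A5 would take up the isobutyrate ketene silyl acetal A6 at C6 under Lewis acid catalysis (Mukaiyama–Michael). KOtBu would then drive the methyl ketone enolate (C9) onto the ester carbon (C10) to give the dione A7.
- In its favour: two skeletal bonds, the quaternary C11 and the ring form in one flask from cheap materials by robust ionic chemistry. In bond economy and scalability it is better than the chosen key step, which forms one skeletal bond. C3 would come from (S)-linalool A8, equal in principle to the use of 8.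
- Against it: C6 is created in a conjugate addition with no nearby control element, so it would need catalyst control on a simple acyclic methyl enone. A7 lacks C15 and both bromine-bearing stereocentres. It would need differentiation of two carbonyls, methylenation at C7 (in competition with the more acidic C9), two stereoselective reductions and two invertive brominations, with β-elimination-prone intermediates throughout.
- Comparison: the shortest route to a six-membered ring but the longest from ring to target. The chosen plan spends its steps before the ring closure and needs only two after it.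

Key step: step 11

Remark: the B-allyl reagent made from the (+)-α-pinene-derived borinate is taken to add to the Si face of aldehyde 3, as it does with other α-branched aldehydes; this gives the S carbinol at C10.

## Route

Step 1
Reactants: 1 methyl 3,3-dimethylpent-4-enoate
Product: 3 methyl 3,3-dimethyl-4-oxobutanoate, via ozonide 2 (not isolated)
Conditions: O3, CH2Cl2, −78 °C; PPh3, −78 °C → rt
Reagents that add atoms: ozone, [O-][O+]=O
Why: Criegee ozonolysis of the only alkene followed by reductive cleavage of the 1,2,4-trioxolane 2; the aldehyde has a quaternary α-carbon and cannot enolise or self-condense, the ester is inert, and no stereocentre is formed.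

Step 2
Reactants: 3 methyl 3,3-dimethyl-4-oxobutanoate; 4 allylmagnesium bromide
Product: 7 (5S)-4,4-dimethyl-5-(prop-2-en-1-yl)oxolan-2-one, via borinate 5 (not isolated), via hydroxy ester 6 (not isolated)
Conditions: (−)-Ipc2BOMe [from (+)-α-pinene], 4, Et2O, −78 °C → rt; 3, −78 °C; NaBO3·4H2O, THF–H2O, rt; TsOH (cat.), CH2Cl2, rt
Reagents that add atoms: none
Why: Brown asymmetric allylboration: the B-allyldiisopinocampheylborane formed from 4 adds through a closed chair transition state to the Si face of the aldehyde and sets C10 as S, and hindered α-quaternary aldehydes are accepted by this reagent; mild oxidation of 5 and acid-catalysed lactonisation of 6, helped by the gem-dimethyl group, give 7 without exposing the ester to free Grignard reagent.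

Step 3
Reactants: 8 (R)-mevalonolactone [(4R)-4-hydroxy-4-methyloxan-2-one]
Product: 9 (3S)-3-hydroxy-3-methyl-5-(phenylselanyl)pentanoic acid
Conditions: (PhSe)2, NaBH4, DMF, rt; 8, 100 °C; aq. HCl
Reagents that add atoms: diphenyl diselenide, c1ccc(cc1)[Se][Se]c1ccccc1
Why: SN2 opening of a lactone at the O-alkyl carbon by the soft benzeneselenolate anion (alkyl–oxygen cleavage) differentiates the two arms of 8 for good; the carbinol carbon is not touched and its descriptor changes to S only because the selenium-bearing arm now ranks higher.

Step 4
Reactants: 9 (3S)-3-hydroxy-3-methyl-5-(phenylselanyl)pentanoic acid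
Product: 10 (3S)-3-methyl-5-(phenylselanyl)pentane-1,3-diol
Conditions: LiAlH4, THF, 0 °C → reflux; H2O, aq. NaOH
Reagents that add atoms: none
Why: Hydride reduction of a carboxylic acid to the primary alcohol; alkyl aryl selenides and tertiary alcohols are inert to LiAlH4 and no stereocentre is involved.

Step 5
Reactants: 10 (3S)-3-methyl-5-(phenylselanyl)pentane-1,3-diol
Product: 12 (3S)-3-methylpent-4-ene-1,3-diol, via selenoxide 11 (not isolated)
Conditions: mCPBA (1.0 equiv), THF, −40 °C; iPr2NH, 60 °C
Reagents that add atoms: none
Why: Selenoxide syn-elimination: selenium is oxidised far faster than any alkene, the primary alkyl selenoxide then eliminates on warming to the terminal vinyl group, and the amine scavenges the selenenic acid so that it cannot add back.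

Step 6
Reactants: 12 (3S)-3-methylpent-4-ene-1,3-diol
Product: 13 (3S)-5-iodo-3-methylpent-1-en-3-ol
Conditions: I2, PPh3, imidazole, CH2Cl2, 0 °C
Reagents that add atoms: iodine, II
Why: Appel-type iodination of the primary hydroxyl; the tertiary allylic hydroxyl is too hindered to form an alkoxyphosphonium ion at this temperature and stays free.

Step 7
Reactants: 13 (3S)-5-iodo-3-methylpent-1-en-3-ol
Product: 14 triethyl{[(3S)-5-iodo-3-methylpent-1-en-3-yl]oxy}silane
Conditions: TESOTf, 2,6-lutidine, CH2Cl2, −78 → 0 °C
Reagents that add atoms: triethylsilyl trifluoromethanesulfonate, CC[Si](CC)(CC)OS(=O)(=O)C(F)(F)F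
Why: Silylation of a hindered tertiary alcohol with a silyl triflate and a hindered pyridine base; the primary iodide does not react.

Step 8
Reactants: 7 (5S)-4,4-dimethyl-5-(prop-2-en-1-yl)oxolan-2-one; 14 triethyl{[(3S)-5-iodo-3-methylpent-1-en-3-yl]oxy}silane
Product: 16 (3S,5S)-4,4-dimethyl-3-[(3S)-3-methyl-3-(triethylsilyloxy)pent-4-en-1-yl]-5-(prop-2-en-1-yl)oxolan-2-one, via lithium enolate 15 (not isolated)
Conditions: LiN(iPr)2, THF, −78 °C; 14, DMPU, −78 → −20 °C
Reagents that add atoms: none
Why: SN2 alkylation of a γ-lactone lithium enolate forms C5–C6; the enolate face syn to the allyl group at C10 is shielded by that group and by the pseudoaxial C11 methyl on the same side, so the iodide should enter anti and set C6 trans to the allyl group (3S in the lactone).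

Step 9
Reactants: 16 (3S,5S)-4,4-dimethyl-3-[(3S)-3-methyl-3-(triethylsilyloxy)pent-4-en-1-yl]-5-(prop-2-en-1-yl)oxolan-2-one; 17 (trimethylsilylmethyl)magnesium chloride (first equivalent)
Product: 19 (4S,6S,9S)-5,5,9-trimethyl-9-(triethylsilyloxy)-6-[3-(trimethylsilyl)prop-1-en-2-yl]undeca-1,10-dien-4-ol, via bis-silylmethyl carbinol 18 (not isolated)
Conditions: CeCl3 (3.5 equiv), 17 (3.5 equiv), THF, −78 °C → rt; aq. NH4Cl; SiO2, CH2Cl2, rt
Reagents that add atoms: (trimethylsilylmethyl)magnesium chloride (the second equivalent of 17), C[Si](C)(C)C[Mg]Cl
Why: Cerium-mediated double addition of 17 to the lactone carbonyl gives 18, in which one Me3SiCH2 group becomes C15 with its silicon and the other becomes the terminal methylene once acid-promoted Peterson elimination expels trimethylsilanol; this is the established conversion of esters and lactones into 2-substituted allylsilanes. The organocerium reagent suppresses enolisation at C6, ring opening frees the C10 hydroxyl, and silica gel is mild enough for the tertiary silyl ether and the allylsilane.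

Step 10
Reactants: 19 (4S,6S,9S)-5,5,9-trimethyl-9-(triethylsilyloxy)-6-[3-(trimethylsilyl)prop-1-en-2-yl]undeca-1,10-dien-4-ol
Product: 20 triethyl{[(3S,6R,8R)-8-bromo-3,7,7-trimethyl-6-[3-(trimethylsilyl)prop-1-en-2-yl]undeca-1,10-dien-3-yl]oxy}silane
Conditions: CBr4, PPh3, 2,6-lutidine, toluene, 0 → 60 °C
Reagents that add atoms: carbon tetrabromide, BrC(Br)(Br)Br
Why: Appel bromination: bromide displaces the alkoxyphosphonium ion from the rear and inverts C10 from S to R; the neopentylic position makes the SN2 slow, so a non-polar solvent, moderate heat and a pyridine buffer are used to hold back ionisation, elimination and protodesilylation.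

Step 11
Reactants: 20 triethyl{[(3S,6R,8R)-8-bromo-3,7,7-trimethyl-6-[3-(trimethylsilyl)prop-1-en-2-yl]undeca-1,10-dien-3-yl]oxy}silane
Product: 21 {[(4R,6R)-4-bromo-5,5-dimethyl-6-[(3S)-3-methyl-3-(triethylsilyloxy)pent-4-en-1-yl]cyclohex-1-en-1-yl]methyl}trimethylsilane
Conditions: RuCl2(=CHPh)(PCy3)(H2IMes) (second-generation Grubbs catalyst, 5 mol %), CH2Cl2 (0.005 M), 40 °C
Reagents that add atoms: none
Why: Olefin metathesis by the Chauvin mechanism: after loss of PCy3 the ruthenium benzylidene exchanges with the unhindered C8 vinyl group by [2+2] cycloaddition and cycloreversion, which puts the metal on C8. The C8 alkylidene then adds across the 1,1-disubstituted C7 alkene to a ruthenacyclobutane whose cycloreversion forms C7=C8 and a ruthenium methylidene, which carries the chain and ends as ethene. The closest known reaction type is ring-closing metathesis of dienes with a 2-(silylmethyl)allyl terminus to cyclic allylsilanes with a trisubstituted ring alkene. Ring A closes as a six-membered carbocycle with both alkene carbons inside the ring, helped by the gem-dimethyl group at C11 and the branch at C6, which hold the two termini close. No stereocentre is created, and C3, C6 and C10 are spectators under these neutral conditions. The step needs site selectivity among three alkenes: the C1=C2 vinyl group sits on a fully substituted carbon with a bulky silyloxy group and should load the catalyst far more slowly than the C8 terminus, the C7 alkene is 1,1-disubstituted and does not initiate, and from the C8 alkylidene the only other closure (onto C2) would need a nine-membered ring. High dilution and gentle heating disfavour dimerisation at C8, and the homoallylic bromide does not bind ruthenium.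

Step 12
Reactants: 21 {[(4R,6R)-4-bromo-5,5-dimethyl-6-[(3S)-3-methyl-3-(triethylsilyloxy)pent-4-en-1-yl]cyclohex-1-en-1-yl]methyl}trimethylsilane
Product: 22 {[(3S)-5-[(1S,3R,5R)-3,5-dibromo-2,2-dimethyl-6-methylidenecyclohexyl]-3-methylpent-1-en-3-yl]oxy}triethylsilane
Conditions: NBS, propylene oxide, CH2Cl2, −78 °C, dark
Reagents that add atoms: N-bromosuccinimide, BrN1C(=O)CCC1=O
Why: Electrophilic bromodesilylation of an allylsilane (SE2′): bromine bonds to C8, the β-silyl cation at C7 loses silicon and the alkene moves to C7=C15, so regiochemistry is fixed by the position of silicon; in the half-chair with the C6 chain pseudoaxial (no A(1,2) strain with CH2SiMe3) and the C10 bromide equatorial, the C–Si bond aligns on the face away from the chain and anti attack, which is also axial attack, should place bromine on C8 cis to the chain and trans to the C10 bromide (8R); the terminal vinyl group is far less nucleophilic than the allylsilane.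

Step 13
Reactants: 22 {[(3S)-5-[(1S,3R,5R)-3,5-dibromo-2,2-dimethyl-6-methylidenecyclohexyl]-3-methylpent-1-en-3-yl]oxy}triethylsilane
Product: 23 (3S)-5-[(1S,3R,5R)-3,5-dibromo-2,2-dimethyl-6-methylidenecyclohexyl]-3-methylpent-1-en-3-ol
Conditions: Et3N·3HF, MeCN, 0 °C → rt
Reagents that add atoms: none
Why: Fluoride-assisted cleavage of a silyl ether under weakly acidic conditions; the reagent offers neither free amine nor naked fluoride, so the secondary allylic bromide and the tertiary allylic alcohol should not ionise, eliminate or be substituted.

## Compound list

1 | methyl 3,3-dimethylpent-4-enoate | COC(=O)CC(C)(C)C=C | starting material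
2 | methyl 3-methyl-3-(1,2,4-trioxolan-3-yl)butanoate (ozonide) | COC(=O)CC(C)(C)C1OCOO1 | intermediate
3 | methyl 3,3-dimethyl-4-oxobutanoate | COC(=O)CC(C)(C)C=O | intermediate
4 | allylmagnesium bromide | C=CC[Mg]Br | starting material
5 | methyl (4S)-4-[bis(isopinocampheyl)boranyloxy]-3,3-dimethylhept-6-enoate (borinate) | COC(=O)CC(C)(C)[C@H](CC=C)OB([C@@H]1C[C@@H]2C[C@H]([C@H]1C)C2(C)C)[C@@H]1C[C@@H]2C[C@H]([C@H]1C)C2(C)C | intermediate
6 | methyl (4S)-4-hydroxy-3,3-dimethylhept-6-enoate | COC(=O)CC(C)(C)[C@@H](O)CC=C | intermediate
7 | (5S)-4,4-dimethyl-5-(prop-2-en-1-yl)oxolan-2-one | O=C1CC(C)(C)[C@H](CC=C)O1 | intermediate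
8 | (R)-mevalonolactone | O=C1C[C@](C)(O)CCO1 | starting material
9 | (3S)-3-hydroxy-3-methyl-5-(phenylselanyl)pentanoic acid | OC(=O)C[C@](C)(O)CC[Se]c1ccccc1 | intermediate
10 | (3S)-3-methyl-5-(phenylselanyl)pentane-1,3-diol | OCC[C@](C)(O)CC[Se]c1ccccc1 | intermediate
11 | (3S)-3-methyl-5-(phenylseleninyl)pentane-1,3-diol (selenoxide, either configuration at selenium) | OCC[C@](C)(O)CC[Se](=O)c1ccccc1 | intermediate
12 | (3S)-3-methylpent-4-ene-1,3-diol | C=C[C@@](C)(O)CCO | intermediate
13 | (3S)-5-iodo-3-methylpent-1-en-3-ol | C=C[C@@](C)(O)CCI | intermediate
14 | triethyl{[(3S)-5-iodo-3-methylpent-1-en-3-yl]oxy}silane | C=C[C@@](C)(O[Si](CC)(CC)CC)CCI | intermediate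
15 | lithium (5S)-4,4-dimethyl-5-(prop-2-en-1-yl)-4,5-dihydrofuran-2-olate (enolate of 7) | [Li]OC1=CC(C)(C)[C@H](CC=C)O1 | intermediate
16 | (3S,5S)-4,4-dimethyl-3-[(3S)-3-methyl-3-(triethylsilyloxy)pent-4-en-1-yl]-5-(prop-2-en-1-yl)oxolan-2-one | C=C[C@@](C)(O[Si](CC)(CC)CC)CC[C@@H]1C(=O)O[C@@H](CC=C)C1(C)C | intermediate
17 | (trimethylsilylmethyl)magnesium chloride | C[Si](C)(C)C[Mg]Cl | starting material
18 | (4S,6S,9S)-6-[2-hydroxy-1,3-bis(trimethylsilyl)propan-2-yl]-5,5,9-trimethyl-9-(triethylsilyloxy)undeca-1,10-dien-4-ol | C=C[C@@](C)(O[Si](CC)(CC)CC)CC[C@H](C(O)(C[Si](C)(C)C)C[Si](C)(C)C)C(C)(C)[C@@H](O)CC=C | intermediate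
19 | (4S,6S,9S)-5,5,9-trimethyl-9-(triethylsilyloxy)-6-[3-(trimethylsilyl)prop-1-en-2-yl]undeca-1,10-dien-4-ol | C=C[C@@](C)(O[Si](CC)(CC)CC)CC[C@H](C(=C)C[Si](C)(C)C)C(C)(C)[C@@H](O)CC=C | intermediate
20 | triethyl{[(3S,6R,8R)-8-bromo-3,7,7-trimethyl-6-[3-(trimethylsilyl)prop-1-en-2-yl]undeca-1,10-dien-3-yl]oxy}silane | C=C[C@@](C)(O[Si](CC)(CC)CC)CC[C@H](C(=C)C[Si](C)(C)C)C(C)(C)[C@H](Br)CC=C | intermediate
21 | {[(4R,6R)-4-bromo-5,5-dimethyl-6-[(3S)-3-methyl-3-(triethylsilyloxy)pent-4-en-1-yl]cyclohex-1-en-1-yl]methyl}trimethylsilane | C=C[C@@](C)(O[Si](CC)(CC)CC)CC[C@@H]1C(C[Si](C)(C)C)=CC[C@@H](Br)C1(C)C | intermediate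
22 | {[(3S)-5-[(1S,3R,5R)-3,5-dibromo-2,2-dimethyl-6-methylidenecyclohexyl]-3-methylpent-1-en-3-yl]oxy}triethylsilane | C=C[C@@](C)(O[Si](CC)(CC)CC)CC[C@@H]1C(=C)[C@H](Br)C[C@@H](Br)C1(C)C | intermediate
23 | (3S)-5-[(1S,3R,5R)-3,5-dibromo-2,2-dimethyl-6-methylidenecyclohexyl]-3-methylpent-1-en-3-ol | C=C[C@@](C)(O)CC[C@@H]1C(=C)[C@H](Br)C[C@@H](Br)C1(C)C | target

## Step count and least certain steps

Total step count: 13. Longest linear sequence: 11 steps (steps 3 to 13, from 8); the other branch (steps 1 and 2) joins at step 8.

Step 11 (key step). The most likely failure is slow closure onto the congested C7 alkene, which carries the branched C6 on one side and CH2SiMe3 on the other. That would leave time for ruthenium hydride-mediated migration of the C8 double bond and for intermolecular metathesis at the same terminus. The fallback exchanges the order of ring closure and bromination. It sets out from 19, whose hydroxyl is tolerated by the catalyst, is smaller than bromine beside the gem-dimethyl carbon, and offers no HBr-loss pathway on prolonged heating. The same catalyst would close 19 to the cyclohexenol allylsilane F1 (hydroxyl cis to the side chain). Appel bromination of F1 (CBr4, PPh3, 2,6-lutidine) with inversion would then return to the route at 21; the hydroxyl of F1 is expected to be axial, so bromide would enter equatorially.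

Step 10. The most likely failure is loss of the activated oxygen by elimination toward C9 (its hydrogens are allylic, and a conjugated diene would result), by methyl migration from C11, or by capture of the developing cation by the allylsilane, because backside attack at the neopentylic carbon is slow. The fallback separates activation from displacement. It sets out from 19, which with chloromethanesulfonyl chloride and pyridine would give the chloromethanesulfonate F2. LiBr in DMPU at 0 °C to rt would then displace the sulfonate with inversion, under conditions that pair a highly active nucleophile with low basicity and a lower temperature, and the route is rejoined at 20.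

Step 12. The most likely failure is poor facial selectivity at C8 if the half-chair with the pseudoaxial chain does not dominate, or equilibration of the kinetic secondary bromide to the primary allylic bromide by traces of bromide.

Step 9. The most likely failure is arrest after the first addition, as the cyclic hemiketal alkoxide or by enolisation of the α-silyl ketone at the hindered carbonyl, so that work-up returns a protodesilylated methyl ketone. The fallback builds the allylsilane by cross-coupling and sets out from 16. Me(MeO)NH·HCl with iPrMgCl would open the lactone to the hydroxy Weinreb amide F3, and Me3SiCl with imidazole would give its trimethylsilyl ether F4. MeMgBr would then give the methyl ketone F5, and KN(SiMe3)2 with PhNTf2 at −78 °C the kinetic enol triflate F6, formed on the methyl side. Kumada coupling of F6 with 17 under Pd(PPh3)4 (zerovalent palladium) would give the silyl-protected allylsilane F7, and K2CO3 in MeOH would remove the trimethylsilyl ether and rejoin the route at 19.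

Step 8. The most likely failure is slow C-alkylation, since the enolate carbon is next to a quaternary carbon and the iodide has a fully substituted γ-carbon; proton transfer and self-condensation could then compete and facial selectivity could erode. The fallback forms C5–C6 by carbonyl addition and sets out from 12 and 7. Et3SiCl and imidazole would convert 12 into the bis(triethylsilyl) ether F8, and Swern conditions ((COCl)2, DMSO, Et3N) would oxidise the primary silyl ether directly to the aldehyde F9. Enolate 15 would add to F9 at −78 °C, again anti to the allyl group, to give the aldol adduct F10 as a mixture at C5 that does not matter. 1,1′-Thiocarbonyldiimidazole would give the thiocarbonylimidazolide F11, and radical deoxygenation with (Me3Si)3SiH and AIBN in toluene at 80 °C would rejoin the route at 16.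

## Further compounds

F1 | step 11 | 6,6-dimethyl-5-[(3S)-3-methyl-3-(triethylsilyloxy)pent-4-en-1-yl]-4-[(trimethylsilyl)methyl]cyclohex-3-en-1-ol, hydroxyl cis to the side chain | C=C[C@@](C)(O[Si](CC)(CC)CC)CC[C@@H]1C(C[Si](C)(C)C)=CC[C@H](O)C1(C)C
F2 | step 10 | chloromethanesulfonate of 19 at the C10 oxygen | C=C[C@@](C)(O[Si](CC)(CC)CC)CC[C@H](C(=C)C[Si](C)(C)C)C(C)(C)[C@@H](OS(=O)(=O)CCl)CC=C
F3 | step 9 | hydroxy Weinreb amide from ring opening of 16 (N-methoxy-N-methyl amide at C7, free C10 hydroxyl) | C=C[C@@](C)(O[Si](CC)(CC)CC)CC[C@H](C(=O)N(C)OC)C(C)(C)[C@@H](O)CC=C
F4 | step 9 | trimethylsilyl ether of F3 at the C10 oxygen | C=C[C@@](C)(O[Si](CC)(CC)CC)CC[C@H](C(=O)N(C)OC)C(C)(C)[C@@H](O[Si](C)(C)C)CC=C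
F5 | step 9 | C7 methyl ketone with C10 trimethylsilyl ether | C=C[C@@](C)(O[Si](CC)(CC)CC)CC[C@H](C(C)=O)C(C)(C)[C@@H](O[Si](C)(C)C)CC=C
F6 | step 9 | C7 enol triflate (terminal alkene) with C10 trimethylsilyl ether | C=C[C@@](C)(O[Si](CC)(CC)CC)CC[C@H](C(=C)OS(=O)(=O)C(F)(F)F)C(C)(C)[C@@H](O[Si](C)(C)C)CC=C
F7 | step 9 | C10 trimethylsilyl ether of 19 | C=C[C@@](C)(O[Si](CC)(CC)CC)CC[C@H](C(=C)C[Si](C)(C)C)C(C)(C)[C@@H](O[Si](C)(C)C)CC=C
F8 | step 8 | (3S)-3-methyl-1,3-bis(triethylsilyloxy)pent-4-ene | C=C[C@@](C)(O[Si](CC)(CC)CC)CCO[Si](CC)(CC)CC
F9 | step 8 | (3S)-3-methyl-3-(triethylsilyloxy)pent-4-enal | C=C[C@@](C)(O[Si](CC)(CC)CC)CC=O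
F10 | step 8 | aldol adduct of 15 and F9 (C5 carbinol, both epimers) | C=C[C@@](C)(O[Si](CC)(CC)CC)CC(O)[C@@H]1C(=O)O[C@@H](CC=C)C1(C)C
F11 | step 8 | O-(imidazol-1-ylthiocarbonyl) derivative of F10 | C=C[C@@](C)(O[Si](CC)(CC)CC)CC(OC(=S)n1ccnc1)[C@@H]1C(=O)O[C@@H](CC=C)C1(C)C
A1 | alternative 1 | methyl (4S)-5,5-dimethyl-4-(3-oxoprop-1-en-2-yl)hept-6-enoate | COC(=O)CC[C@H](C(=C)C=O)C(C)(C)C=C
A2 | alternative 1 | methyl 3-(3-bromo-5-hydroxy-2,2-dimethyl-6-methylenecyclohexyl)propanoate, hydroxyl and bromide cis to each other and trans to the ester arm | COC(=O)CC[C@@H]1C(=C)[C@@H](O)C[C@@H](Br)C1(C)C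
A3 | alternative 2 | acyclic (E)-1,7-enyne with anti triethylsilyl ethers at C8 and C10 and a tert-butyldimethylsilyl ether at C3 | C#C[C@@H](O[Si](CC)(CC)CC)C[C@H](O[Si](CC)(CC)CC)C(C)(C)/C=C/C[C@](C)(O[Si](C)(C)C(C)(C)C)C=C
A4 | alternative 2 | tris-silylated cyclised triol (C8 and C10 triethylsilyl ethers anti, chain cis to the C10 oxygen) | C=C[C@@](C)(O[Si](C)(C)C(C)(C)C)CC[C@@H]1C(=C)[C@@H](O[Si](CC)(CC)CC)C[C@H](O[Si](CC)(CC)CC)C1(C)C
A5 | alternative 3 | (3E,7S)-7-methyl-7-(triethylsilyloxy)nona-3,8-dien-2-one | CC(=O)/C=C/CC[C@](C)(O[Si](CC)(CC)CC)C=C
A6 | alternative 3 | (1-methoxy-2-methylprop-1-enyloxy)trimethylsilane | COC(O[Si](C)(C)C)=C(C)C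
A7 | alternative 3 | 4,4-dimethyl-5-[(S)-3-methyl-3-(triethylsilyloxy)pent-4-enyl]cyclohexane-1,3-dione, ring centre as in 23 | C=C[C@@](C)(O[Si](CC)(CC)CC)CC[C@@H]1CC(=O)CC(=O)C1(C)C
A8 | alternative 3 | (S)-linalool | C=C[C@@](C)(O)CCC=C(C)C
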